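**Strategy**

The synthesis rests on the bond between the catechol ring and the aryl-bearing carbon of the 1,4-dioxane ring. That carbon lies β to the neighbouring ring carbon, whose CH2OH group is carried as a methyl ester. The flat, achiral 1,4-benzodioxine-2-carboxylate 9 is therefore a cyclic β-aryloxy acrylate. Rhodium-catalysed asymmetric conjugate addition of arylboronic acid 4 joins the two halves and sets the aryl-bearing stereocentre under ligand control. Protonation of the enolate anti to the new aryl group should set the neighbouring centre in the cis sense. A Wittig reaction and one DIBAL-H reduction of two esters and two pivalates complete the route.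

Key step: step 6

Remark on the target: the SMILES encodes the cis-(2S,3R) benzodioxane, with aryl and CH2OH on the same face.
Assumption: the sense of induction of the (S)-BINAP catalyst in step 6 is assigned by analogy; if a test run shows the opposite sense, (R)-BINAP is used and nothing else changes.

**Route**

Step 1
Reactants: 1 3-methoxycatechol
Product: 2 3-methoxy-1,2-phenylene bis(2,2-dimethylpropanoate)
Conditions: PivCl, Et3N, DMAP (cat.), CH2Cl2, 0 °C to rt
Reagents that add atoms: pivaloyl chloride, CC(C)(C)C(Cl)=O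
Why: DMAP-catalysed O-acylation of both phenols gives pivalates that should survive borylation, the neutral aqueous key step and the Wittig step, and that are removed by the final hydride reduction.

Step 2
Reactants: 2 3-methoxy-1,2-phenylene bis(2,2-dimethylpropanoate)
Product: 4 [3-methoxy-4,5-bis(2,2-dimethylpropanoyloxy)phenyl]boronic acid, via aryl pinacol boronate 3 (not isolated)
Conditions: [Ir(OMe)(cod)]2 (cat.), dtbpy, B2pin2, THF, 80 °C; then NaIO4, NH4OAc, acetone/H2O, rt
Reagents that add atoms: bis(pinacolato)diboron, CC1(C)OB(OC1(C)C)B1OC(C)(C)C(C)(C)O1; water, O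
Why: Sterically controlled iridium-catalysed C–H borylation (Hartwig–Miyaura) should go to C5, the only C–H without an ortho substituent, and periodate cleavage of the pinacol unit frees the boronic acid.

Step 3
Reactants: 5 5-hydroxyvanillin (3,4-dihydroxy-5-methoxybenzaldehyde)
Product: 6 methyl 2-(4-formyl-2-hydroxy-6-methoxyphenoxy)acetate
Conditions: BrCH2CO2Me (1.05 equiv), Li2CO3, DMF, 45 °C
Reagents that add atoms: methyl bromoacetate, COC(=O)CBr
Why: Williamson ether synthesis under weak-base control, in which only the more acidic 4-OH (para to the formyl group) is deprotonated and alkylated, so the future ester-bearing carbon sits on the oxygen next to the methoxy group.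

Step 4
Reactants: 6 methyl 2-(4-formyl-2-hydroxy-6-methoxyphenoxy)acetate
Product: 8 methyl 6-formyl-8-methoxy-1,4-benzodioxine-2-carboxylate, via enamino ester 7 (not isolated)
Conditions: t-BuOCH(NMe2)2, toluene, 80 °C; then AcOH, 80 °C
Reagents that add atoms: tert-butoxybis(dimethylamino)methane (Bredereck's reagent), CC(C)(C)OC(N(C)C)N(C)C
Why: Bredereck aminomethylenation of the aryloxyacetate CH2, then acid-promoted addition–elimination of the neighbouring phenol at the enamine carbon (6-exo-trig, loss of Me2NH), the same condensation/cyclisation that turns o-hydroxyaryl enaminones into chromones.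

Step 5
Reactants: 8 methyl 6-formyl-8-methoxy-1,4-benzodioxine-2-carboxylate
Product: 9 methyl 6-(1,3-dioxolan-2-yl)-8-methoxy-1,4-benzodioxine-2-carboxylate
Conditions: HOCH2CH2OH, PPTS (cat.), toluene, reflux, Dean–Stark
Reagents that add atoms: ethylene glycol, OCCO
Why: Acid-catalysed acetalisation with azeotropic removal of water masks the aldehyde against 1,2-arylation in the key step, while the weak acid should leave the push–pull enol ether alone.

Step 6
Reactants: 9 methyl 6-(1,3-dioxolan-2-yl)-8-methoxy-1,4-benzodioxine-2-carboxylate; 4 [3-methoxy-4,5-bis(2,2-dimethylpropanoyloxy)phenyl]boronic acid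
Product: 11 methyl (2S,3S)-6-formyl-8-methoxy-3-[3-methoxy-4,5-bis(2,2-dimethylpropanoyloxy)phenyl]-2,3-dihydro-1,4-benzodioxine-2-carboxylate (cis), via dioxolane adduct 10 (not isolated)
Conditions: [Rh(OH)((S)-binap)]2 (cat.), 4 (2.5 equiv), dioxane/H2O 10:1, 50 °C; then 1 M HCl, THF, rt
Reagents that add atoms: water, O
Why: Proposed new method: the arylrhodium(I) species formed by transmetallation of 4 adds across the C2=C3 bond of 9 with aryl to C3 and rhodium to C2, and water hydrolyses the resulting rhodium oxa-π-allyl enolate to the ester and Rh–OH. The closest known reaction type is the Hayashi–Miyaura asymmetric 1,4-addition of arylboronic acids to unsaturated esters, to β-aryloxy enones (chromones) and, with kinetic cis protonation, to 1-nitrocyclohexene; an α,β-dioxygenated acrylate held in a 1,4-dioxine ring has not been shown as acceptor. No ring is closed, the dioxine ring is carried through intact. C3 is set by the ligand, whose quadrants should place the aryl group on the Si face of C3 (3S); C2 is set by the substrate, because the enolate is protonated on the face away from the new pseudoaxial aryl group, which gives the kinetic cis (2S) ester. Regioselectivity is secured by the ester, which directs rhodium to C2, and chemoselectivity by the dioxolane (no 1,2-arylation of an aldehyde) and by base-free conditions that avoid epimerisation to the trans ester and β-aryloxide loss.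

Step 7
Reactants: 11 methyl (2S,3S)-6-formyl-8-methoxy-3-[3-methoxy-4,5-bis(2,2-dimethylpropanoyloxy)phenyl]-2,3-dihydro-1,4-benzodioxine-2-carboxylate
Product: 12 methyl (2S,3S)-8-methoxy-6-[(E)-3-methoxy-3-oxoprop-1-en-1-yl]-3-[3-methoxy-4,5-bis(2,2-dimethylpropanoyloxy)phenyl]-2,3-dihydro-1,4-benzodioxine-2-carboxylate (cis)
Conditions: Ph3P=CHCO2Me, toluene, 50 °C
Reagents that add atoms: methyl (triphenylphosphoranylidene)acetate, COC(=O)C=P(c1ccccc1)(c1ccccc1)c1ccccc1
Why: Wittig olefination with a stabilised ylide should give the (E)-cinnamate and, being free of added base, leave the epimerisable cis α-aryloxy ester untouched.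

Step 8
Reactants: 12 methyl (2S,3S)-8-methoxy-6-[(E)-3-methoxy-3-oxoprop-1-en-1-yl]-3-[3-methoxy-4,5-bis(2,2-dimethylpropanoyloxy)phenyl]-2,3-dihydro-1,4-benzodioxine-2-carboxylate
Product: 13 5-[(2S,3R)-3-(hydroxymethyl)-7-[(E)-3-hydroxyprop-1-en-1-yl]-5-methoxy-2,3-dihydro-1,4-benzodioxin-2-yl]-3-methoxybenzene-1,2-diol (target, cis)
Conditions: DIBAL-H (excess), CH2Cl2, −78 to 0 °C; degassed aq. Rochelle salt
Reagents that add atoms: none
Why: DIBAL-H hydride reduction should convert both methyl esters into primary alcohols (1,2-reduction of the cinnamate to the allylic alcohol) and cleave both aryl pivalates in one operation, under cold non-basic conditions that do not touch the two stereocentres.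

**Compound list**

1 | 3-methoxycatechol (3-methoxybenzene-1,2-diol) | COc1cccc(O)c1O | starting material
2 | 3-methoxy-1,2-phenylene bis(2,2-dimethylpropanoate) | COc1cccc(OC(=O)C(C)(C)C)c1OC(=O)C(C)(C)C | intermediate
3 | 3-methoxy-5-(4,4,5,5-tetramethyl-1,3,2-dioxaborolan-2-yl)-1,2-phenylene bis(2,2-dimethylpropanoate) | COc1cc(B2OC(C)(C)C(C)(C)O2)cc(OC(=O)C(C)(C)C)c1OC(=O)C(C)(C)C | intermediate (not isolated)
4 | [3-methoxy-4,5-bis(2,2-dimethylpropanoyloxy)phenyl]boronic acid | COc1cc(B(O)O)cc(OC(=O)C(C)(C)C)c1OC(=O)C(C)(C)C | intermediate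
5 | 5-hydroxyvanillin (3,4-dihydroxy-5-methoxybenzaldehyde) | COc1cc(C=O)cc(O)c1O | starting material
6 | methyl 2-(4-formyl-2-hydroxy-6-methoxyphenoxy)acetate | COC(=O)COc1c(O)cc(C=O)cc1OC | intermediate
7 | methyl (Z)-3-(dimethylamino)-2-(4-formyl-2-hydroxy-6-methoxyphenoxy)prop-2-enoate | COC(=O)/C(Oc1c(O)cc(C=O)cc1OC)=C/N(C)C | intermediate (not isolated)
8 | methyl 6-formyl-8-methoxy-1,4-benzodioxine-2-carboxylate | COC(=O)C1=COc2cc(C=O)cc(OC)c2O1 | intermediate
9 | methyl 6-(1,3-dioxolan-2-yl)-8-methoxy-1,4-benzodioxine-2-carboxylate | COC(=O)C1=COc2cc(C3OCCO3)cc(OC)c2O1 | intermediate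
10 | methyl (2S,3S)-6-(1,3-dioxolan-2-yl)-8-methoxy-3-[3-methoxy-4,5-bis(2,2-dimethylpropanoyloxy)phenyl]-2,3-dihydro-1,4-benzodioxine-2-carboxylate (cis) | COc1cc([C@@H]2Oc3cc(C4OCCO4)cc(OC)c3O[C@@H]2C(=O)OC)cc(OC(=O)C(C)(C)C)c1OC(=O)C(C)(C)C | intermediate (not isolated)
11 | methyl (2S,3S)-6-formyl-8-methoxy-3-[3-methoxy-4,5-bis(2,2-dimethylpropanoyloxy)phenyl]-2,3-dihydro-1,4-benzodioxine-2-carboxylate (cis) | COc1cc([C@@H]2Oc3cc(C=O)cc(OC)c3O[C@@H]2C(=O)OC)cc(OC(=O)C(C)(C)C)c1OC(=O)C(C)(C)C | intermediate
12 | methyl (2S,3S)-8-methoxy-6-[(E)-3-methoxy-3-oxoprop-1-en-1-yl]-3-[3-methoxy-4,5-bis(2,2-dimethylpropanoyloxy)phenyl]-2,3-dihydro-1,4-benzodioxine-2-carboxylate (cis) | COc1cc([C@@H]2Oc3cc(/C=C/C(=O)OC)cc(OC)c3O[C@@H]2C(=O)OC)cc(OC(=O)C(C)(C)C)c1OC(=O)C(C)(C)C | intermediate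
13 | 5-[(2S,3R)-3-(hydroxymethyl)-7-[(E)-3-hydroxyprop-1-en-1-yl]-5-methoxy-2,3-dihydro-1,4-benzodioxin-2-yl]-3-methoxybenzene-1,2-diol | COc1cc([C@@H]2Oc3cc(/C=C/CO)cc(OC)c3O[C@@H]2CO)cc(O)c1O | target

**Step count**

Total: 8 steps. Longest linear sequence: 6 steps (steps 3 to 8, from 5-hydroxyvanillin); the boronic acid branch has 2 steps.

**Steps most likely to fail**

1. Step 6 (Proposed new method). The donor-substituted alkene may insert into the aryl–rhodium bond so slowly that protodeboronation of 4 takes over. The rhodium enolate may open the dioxine ring by β-aryloxide elimination. Protonation may occur on the wrong face, or the product may epimerise. The fallback makes the same aryl–carbon bond by cross-coupling and sets both centres by hydrogenation. It sets out from 9: bromine addition and dehydrobromination (Br2, CH2Cl2, −78 °C; then Et3N) should give methyl 3-bromo-6-(1,3-dioxolan-2-yl)-8-methoxy-1,4-benzodioxine-2-carboxylate F1. Suzuki–Miyaura coupling of F1 with 4 (Pd(dppf)Cl2, K3PO4, dioxane/H2O, 70 °C) should give methyl 6-(1,3-dioxolan-2-yl)-8-methoxy-3-[3-methoxy-4,5-bis(2,2-dimethylpropanoyloxy)phenyl]-1,4-benzodioxine-2-carboxylate F2. Asymmetric hydrogenation of the tetrasubstituted enol ether acrylate (Rh(I)/chiral bisphosphine, H2 under pressure) adds both hydrogens to one face and should give the cis ester. The fallback comes back to the route at 10, which is then hydrolysed to 11 as in the second half of step 6.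

2. Step 4. The aminomethylenation may stall because the free phenoxide and the aldehyde consume the aminal ester, or the phenol may close onto the ester (lactonisation) instead of the enamine carbon. The fallback brings in the ring CH carbon as an acetal inside the alkylating agent. It sets out from 5. Methyl 2-bromo-3,3-dimethoxypropanoate F3 is prepared from methyl (E)-3-methoxyacrylate with NBS in MeOH. Alkylation of 5 with F3 (Li2CO3, DMF) at the more acidic 4-OH should give methyl 2-(4-formyl-2-hydroxy-6-methoxyphenoxy)-3,3-dimethoxypropanoate F4. Acid-catalysed transacetalisation (TsOH, toluene, reflux, removal of MeOH) should close the ring to methyl 6-formyl-3,8-dimethoxy-2,3-dihydro-1,4-benzodioxine-2-carboxylate F5, which loses methanol under the same conditions. The fallback comes back to the route at 8.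

3. Step 3. Alkylation may occur at the wrong hydroxyl or at both, which would carry the wrong ring regiochemistry through the whole route. The fallback introduces the second oxygen only after O-alkylation of a mono-phenol, so no choice between hydroxyls arises. It sets out from commercial 5-iodovanillin F6 and methyl bromoacetate (K2CO3, DMF), which should give methyl 2-(4-formyl-2-iodo-6-methoxyphenoxy)acetate F7. Miyaura borylation (B2pin2, Pd(dppf)Cl2, KOAc, dioxane, 80 °C) should give methyl 2-[4-formyl-2-methoxy-6-(4,4,5,5-tetramethyl-1,3,2-dioxaborolan-2-yl)phenoxy]acetate F8. Oxidation of the C–B bond with trimethylamine N-oxide (CH2Cl2, rt), which should not trigger Dakin oxidation of the aldehyde, gives the phenol. The fallback comes back to the route at 6.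

**Further compounds**

F1 | step 6 | methyl 3-bromo-6-(1,3-dioxolan-2-yl)-8-methoxy-1,4-benzodioxine-2-carboxylate | COC(=O)C1=C(Br)Oc2cc(C3OCCO3)cc(OC)c2O1
F2 | step 6 | methyl 6-(1,3-dioxolan-2-yl)-8-methoxy-3-[3-methoxy-4,5-bis(2,2-dimethylpropanoyloxy)phenyl]-1,4-benzodioxine-2-carboxylate | COC(=O)C1=C(c2cc(OC)c(OC(=O)C(C)(C)C)c(OC(=O)C(C)(C)C)c2)Oc2cc(C3OCCO3)cc(OC)c2O1
F3 | step 4 | methyl 2-bromo-3,3-dimethoxypropanoate (racemic) | COC(=O)C(Br)C(OC)OC
F4 | step 4 | methyl 2-(4-formyl-2-hydroxy-6-methoxyphenoxy)-3,3-dimethoxypropanoate (racemic) | COC(=O)C(Oc1c(O)cc(C=O)cc1OC)C(OC)OC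
F5 | step 4 | methyl 6-formyl-3,8-dimethoxy-2,3-dihydro-1,4-benzodioxine-2-carboxylate (mixture of diastereomers) | COC(=O)C1Oc2c(OC)cc(C=O)cc2OC1OC
F6 | step 3 | 5-iodovanillin (4-hydroxy-3-iodo-5-methoxybenzaldehyde, purchased) | COc1cc(C=O)cc(I)c1O
F7 | step 3 | methyl 2-(4-formyl-2-iodo-6-methoxyphenoxy)acetate | COC(=O)COc1c(I)cc(C=O)cc1OC
F8 | step 3 | methyl 2-[4-formyl-2-methoxy-6-(4,4,5,5-tetramethyl-1,3,2-dioxaborolan-2-yl)phenoxy]acetate | COC(=O)COc1c(B2OC(C)(C)C(C)(C)O2)cc(C=O)cc1OC
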